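**Plan**

- Locants: lactone O1, C2 (C=O), C3–C7; carbinol C8 and chain C9–C13 on C7; chain C1′–C5′ on C3. The retrosynthesis cuts, in order: the three O–Si bonds; C10–C11 and C3–C1′ (two B-alkyl Suzuki couplings); the C3–I bond and the C3=C4 unsaturation; O1 out of the ring (O1–C2 and O1–C7 replaced by a C2–C7 bond of a cyclohexanone); and last C7–C8 (aldol).
- Enabling feature: in the seven-membered ring, O1 lies between the carbonyl C2 and the methyl-bearing quaternary C7, and C7 carries the oxygenated C8. This array is what a peracid leaves when it inserts oxygen beside the quaternary α-carbon of a 2-methyl-2-(1-hydroxyallyl)cyclohexanone, i.e. an acrolein aldol of 2-methylcyclohexanone.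
- Forward order: 2-methylcyclohexanone → tetrasubstituted enol silane → aldol with acrolein → resolution → silyl ether → oxygen insertion, which turns the six-membered carbocycle into the seven-membered lactone (the only ring-forming event) → C3=C4 and C3–I → coupling of the C1′–C5′ chain → hydroboration of the vinyl group and coupling of C11–C13 → desilylation.
- Stereochemistry: the C7/C8 relative configuration comes from the chair aldol transition state and the absolute configuration (7R,8R) from a Sharpless kinetic resolution with D-(−)-DIPT. Both survive the oxygen insertion because the quaternary carbon migrates with retention. Each Z alkene comes from a geometrically defined vinyl iodide (anti carbomagnesiation of propargyl alcohol, trans hydroalumination of but-2-yn-1-ol) coupled with retention.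

Key step: step 5

Remarks: TBS = tert-butyldimethylsilyl and TBSO = its ether. Racemic 5 is written as the 1:1 pair of its enantiomers. Selenide 11 is a pair of C3 epimers, so C3 is left undefined in its SMILES. CIP analysis of the target gives 7R,8R and Z for both side-chain alkenes.

**Route**

Step 1
Reactants: 1 2-methylcyclohexanone (racemic)
Product: 2 2-methyl-1-(trimethylsilyloxy)cyclohex-1-ene
Conditions: TMSCl, Et3N, DMF, 130 °C; fractional distillation
Reagents that add atoms: chlorotrimethylsilane, C[Si](C)(C)Cl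
Why: Silylation under equilibrating conditions favours the tetrasubstituted enol silane (thermodynamic silyl enol ether formation) and distillation removes the minor trisubstituted isomer, so the enolate regiochemistry is fixed before the C–C bond is made.

Step 2
Reactants: 2 2-methyl-1-(trimethylsilyloxy)cyclohex-1-ene; 3 acrolein
Product: 5 rac-(2R*,1′R*)-2-(1-hydroxyprop-2-en-1-yl)-2-methylcyclohexan-1-one, via lithium 2-methylcyclohex-1-en-1-olate 4 (not isolated)
Conditions: MeLi, THF, 0 °C → rt; then 3, −78 °C; AcOH, −78 °C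
Reagents that add atoms: none
Why: MeLi cleaves the O–Si bond to give the regiodefined enolate 4, which adds 1,2 to acrolein at −78 °C (lithium enolate aldol addition) through a chair Zimmerman–Traxler transition state with the vinyl group equatorial, so that the ring CH2 trans to the enolate oxygen ends up anti to the new hydroxyl and the quaternary carbon and the carbinol are set together as the (2R*,1′R*) pair, the minor syn isomer being removed by chromatography.

Step 3
Reactants: 5 rac-(2R*,1′R*)-2-(1-hydroxyprop-2-en-1-yl)-2-methylcyclohexan-1-one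
Product: 6 (R)-2-[(R)-1-hydroxyprop-2-en-1-yl]-2-methylcyclohexan-1-one
Conditions: Ti(OiPr)4 (cat.), D-(−)-DIPT (cat.), t-BuOOH (0.6 equiv), 4 Å MS, CH2Cl2, −20 °C
Reagents that add atoms: none
Why: In this Sharpless kinetic resolution of a secondary allylic alcohol, the Ti(OiPr)4–D-(−)-DIPT catalyst should epoxidise the (1′S) carbinol of the (2S,1′S) enantiomer much faster, so that past half conversion the (2R,1′R) alcohol remains and is separated from the more polar erythro epoxy alcohol, no stereocentre being created in the material carried on.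

Step 4
Reactants: 6 (R)-2-[(R)-1-hydroxyprop-2-en-1-yl]-2-methylcyclohexan-1-one
Product: 7 (R)-2-[(R)-1-(TBSO)prop-2-en-1-yl]-2-methylcyclohexan-1-one
Conditions: TBSOTf, 2,6-lutidine, CH2Cl2, −78 → 0 °C
Reagents that add atoms: tert-butyldimethylsilyl trifluoromethanesulfonate, CC(C)(C)[Si](C)(C)OS(=O)(=O)C(F)(F)F
Why: A silyl triflate with a hindered pyridine base silylates even a neopentyl-type secondary alcohol at low temperature (standard silyl ether formation) and avoids the alkoxide that could trigger retro-aldol cleavage.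

Step 5
Reactants: 7 (R)-2-[(R)-1-(TBSO)prop-2-en-1-yl]-2-methylcyclohexan-1-one
Product: 9 (R)-7-[(R)-1-(TBSO)prop-2-en-1-yl]-7-methyloxepan-2-one, via Criegee adduct 8 (not isolated)
Conditions: mCPBA, NaHCO3, CH2Cl2, 0 °C → rt
Reagents that add atoms: 3-chloroperoxybenzoic acid, OOC(=O)c1cccc(Cl)c1
Why: The peracid adds to the ketone carbonyl of 7 to give the tetrahedral Criegee adduct 8, and the bond from the quaternary carbon to the former carbonyl carbon then shifts to the proximal peroxide oxygen, antiperiplanar to the O–O bond, as 3-chlorobenzoate leaves. This is a Baeyer–Villiger oxidation, the closest known case being the peracid ring expansion of 2,2-dialkylcyclohexanones to 7,7-dialkyloxepan-2-ones. The oxepanone is closed by a one-atom ring expansion (1,2-shift from carbon to oxygen within a six-membered carbocycle) and not by cyclisation of an open chain, so no lactonisation onto a hindered tertiary alcohol is needed. No stereocentre is created: the quaternary carbon migrates with retention and the silyloxy carbon is a spectator, so the aldol-derived pair becomes C7 and C8 unchanged. The step needs regioselectivity for migration of the fully substituted carbon over the ring CH2, which the higher migratory aptitude of a tertiary alkyl group secures, and chemoselectivity for the ketone over the alkene, which is secured because the only alkene is a monosubstituted vinyl group deactivated by the allylic silyl ether. The NaHCO3 buffer keeps 3-chlorobenzoic acid from cleaving the silyl ether or opening the lactone.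

Step 6
Reactants: 9 (R)-7-[(R)-1-(TBSO)prop-2-en-1-yl]-7-methyloxepan-2-one
Product: 11 (7R)-7-[(R)-1-(TBSO)prop-2-en-1-yl]-7-methyl-3-(phenylselanyl)oxepan-2-one (C3 epimers), via lactone lithium enolate 10 (not isolated)
Conditions: LiN(iPr)2, THF, −78 °C; then PhSeBr, −78 °C
Reagents that add atoms: benzeneselenenyl bromide, Br[Se]c1ccccc1
Why: Deprotonation can occur only at C3 because C7 carries no hydrogen, and enolate 10 is selenenylated by PhSeBr at −78 °C far faster than the reagent can add to the deactivated vinyl group (α-selenenylation of a lactone enolate), the C3 configuration being of no consequence because it is removed in step 7.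

Step 7
Reactants: 11 (7R)-7-[(R)-1-(TBSO)prop-2-en-1-yl]-7-methyl-3-(phenylselanyl)oxepan-2-one
Product: 13 (R)-7-[(R)-1-(TBSO)prop-2-en-1-yl]-7-methyl-6,7-dihydrooxepin-2(5H)-one, via selenoxide 12 (not isolated)
Conditions: 30% H2O2, pyridine, CH2Cl2, 0 °C → rt
Reagents that add atoms: none
Why: Oxidation gives selenoxide 12, which undergoes syn-elimination below room temperature toward C4, the only β-carbon, to give the C3=C4 enoate (selenoxide elimination), while the electron-poor vinyl group is not epoxidised.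

Step 8
Reactants: 13 (R)-7-[(R)-1-(TBSO)prop-2-en-1-yl]-7-methyl-6,7-dihydrooxepin-2(5H)-one
Product: 14 (R)-7-[(R)-1-(TBSO)prop-2-en-1-yl]-3-iodo-7-methyl-6,7-dihydrooxepin-2(5H)-one
Conditions: I2, pyridine, CH2Cl2, 0 °C → rt
Reagents that add atoms: iodine, [I][I]
Why: Amine-promoted α-iodination of a conjugated carbonyl compound (addition–iodination–elimination across C3/C4) places iodine only at C3, and the isolated vinyl group does not add iodine irreversibly under these conditions.

Step 9
Reactants: 15 prop-2-yn-1-ol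
Product: 17 (Z)-3-iodo-2-methylprop-2-en-1-ol, via alkenylmagnesium alkoxide 16 (not isolated)
Conditions: MeMgBr, CuI (cat.), THF, −10 °C → rt; then I2, −10 °C → rt
Reagents that add atoms: methylmagnesium bromide, C[Mg]Br; iodine, [I][I]
Why: Copper-catalysed carbomagnesiation of the propargylic alkoxide is anti (methyl to C2, magnesium to C3, held cis to the CH2O group in chelate 16), and iodinolysis with retention fixes the Z geometry with iodine cis to CH2OH.

Step 10
Reactants: 17 (Z)-3-iodo-2-methylprop-2-en-1-ol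
Product: 18 (Z)-tert-butyl[(3-iodo-2-methylprop-2-en-1-yl)oxy]dimethylsilane
Conditions: TBSCl, imidazole, CH2Cl2, 0 °C → rt
Reagents that add atoms: tert-butyldimethylsilyl chloride, CC(C)(C)[Si](C)(C)Cl
Why: Standard silylation of a primary allylic alcohol, to which the vinyl iodide is inert.

Step 11
Reactants: 18 (Z)-tert-butyl[(3-iodo-2-methylprop-2-en-1-yl)oxy]dimethylsilane
Product: 19 (Z)-tert-butyldimethyl[(2-methylpenta-2,4-dien-1-yl)oxy]silane
Conditions: CH2=CHSnBu3, PdCl2(MeCN)2 (cat.), DMF, rt
Reagents that add atoms: tributyl(vinyl)stannane, C=C[Sn](CCCC)(CCCC)CCCC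
Why: Stille coupling of a vinyl iodide with a vinylstannane proceeds with retention of the alkene geometry at room temperature, giving the Z diene.

Step 12
Reactants: 14 (R)-7-[(R)-1-(TBSO)prop-2-en-1-yl]-3-iodo-7-methyl-6,7-dihydrooxepin-2(5H)-one; 19 (Z)-tert-butyldimethyl[(2-methylpenta-2,4-dien-1-yl)oxy]silane
Product: 21 (R)-3-[(Z)-5-(TBSO)-4-methylpent-3-en-1-yl]-7-[(R)-1-(TBSO)prop-2-en-1-yl]-7-methyl-6,7-dihydrooxepin-2(5H)-one, via B-alkyl-9-BBN 20 (not isolated)
Conditions: 19 (slight excess), 9-BBN, THF, 0 °C → rt; then 14, PdCl2(dppf) (cat.), AsPh3, Cs2CO3, DMF/H2O, rt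
Reagents that add atoms: none
Why: 9-BBN adds anti-Markovnikov to the terminal double bond of the diene, leaving the trisubstituted alkene, and the primary borane 20 undergoes B-alkyl Suzuki–Miyaura coupling with the α-iodoenoate to form C3–C1′, the excess of diene ensuring that no B–H remains to reach the vinyl group of 14.

Step 13
Reactants: 22 but-2-yn-1-ol
Product: 24 (Z)-3-iodobut-2-en-1-ol, via alkenylalanate 23 (not isolated)
Conditions: NaAlH2(OCH2CH2OMe)2, Et2O, 0 °C → rt; then I2, THF, −78 → 0 °C
Reagents that add atoms: iodine, [I][I]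
Why: Hydroxyl-directed trans-hydroalumination delivers hydride to C2 and aluminium to C3 within the five-membered alanate 23, and iodinolysis with retention gives the Z vinyl iodide with iodine cis to CH2OH.

Step 14
Reactants: 24 (Z)-3-iodobut-2-en-1-ol
Product: 25 (Z)-tert-butyl[(3-iodobut-2-en-1-yl)oxy]dimethylsilane
Conditions: TBSCl, imidazole, CH2Cl2, 0 °C → rt
Reagents that add atoms: tert-butyldimethylsilyl chloride, CC(C)(C)[Si](C)(C)Cl
Why: Standard silylation of a primary allylic alcohol, needed so that the last step can free all three hydroxyls together.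

Step 15
Reactants: 21 (R)-3-[(Z)-5-(TBSO)-4-methylpent-3-en-1-yl]-7-[(R)-1-(TBSO)prop-2-en-1-yl]-7-methyl-6,7-dihydrooxepin-2(5H)-one; 25 (Z)-tert-butyl[(3-iodobut-2-en-1-yl)oxy]dimethylsilane
Product: 27 (R)-7-[(R,Z)-1,6-bis(TBSO)-4-methylhex-4-en-1-yl]-3-[(Z)-5-(TBSO)-4-methylpent-3-en-1-yl]-7-methyl-6,7-dihydrooxepin-2(5H)-one, via B-alkyl-9-BBN 26 (not isolated)
Conditions: 21, 9-BBN, THF, 0 °C → rt; then 25, PdCl2(dppf) (cat.), AsPh3, Cs2CO3, DMF/H2O, rt
Reagents that add atoms: none
Why: 9-BBN hydroborates the terminal vinyl group much faster than the trisubstituted alkene or the conjugated lactone, and borane 26 couples with the vinyl iodide with retention of its Z geometry (B-alkyl Suzuki–Miyaura coupling), joining C10 to C11.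

Step 16
Reactants: 27 (R)-7-[(R,Z)-1,6-bis(TBSO)-4-methylhex-4-en-1-yl]-3-[(Z)-5-(TBSO)-4-methylpent-3-en-1-yl]-7-methyl-6,7-dihydrooxepin-2(5H)-one
Product: 28 (R)-7-[(R,Z)-1,6-dihydroxy-4-methylhex-4-en-1-yl]-3-[(Z)-5-hydroxy-4-methylpent-3-en-1-yl]-7-methyl-6,7-dihydrooxepin-2(5H)-one
Conditions: HF·pyridine, pyridine, THF, 0 °C → rt
Reagents that add atoms: none
Why: Fluoride cleaves all three Si–O bonds (global desilylation) under buffered, non-basic conditions that leave the enoate lactone, both Z alkenes and both stereocentres untouched, the hindered C8 ether being the last to go.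

**Compound list**

1 | 2-methylcyclohexanone (racemic) | CC1CCCCC1=O | starting material
2 | 2-methyl-1-(trimethylsilyloxy)cyclohex-1-ene | CC1=C(O[Si](C)(C)C)CCCC1 | intermediate
3 | acrolein (prop-2-enal) | C=CC=O | starting material
4 | lithium 2-methylcyclohex-1-en-1-olate | CC1=C([O-])CCCC1.[Li+] | intermediate (not isolated)
5 | rac-(2R*,1′R*)-2-(1-hydroxyprop-2-en-1-yl)-2-methylcyclohexan-1-one (anti aldol, both enantiomers written) | O=C1CCCC[C@]1(C)[C@H](O)C=C.O=C1CCCC[C@@]1(C)[C@@H](O)C=C | intermediate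
6 | (R)-2-[(R)-1-hydroxyprop-2-en-1-yl]-2-methylcyclohexan-1-one | O=C1CCCC[C@]1(C)[C@H](O)C=C | intermediate
7 | (R)-2-[(R)-1-(tert-butyldimethylsilyloxy)prop-2-en-1-yl]-2-methylcyclohexan-1-one | O=C1CCCC[C@]1(C)[C@H](O[Si](C)(C)C(C)(C)C)C=C | intermediate
8 | Criegee adduct: (2R)-2-[(R)-1-(tert-butyldimethylsilyloxy)prop-2-en-1-yl]-1-hydroxy-2-methylcyclohexyl 3-chlorobenzoperoxoate (C1 undefined) | OC1(OOC(=O)c2cccc(Cl)c2)CCCC[C@]1(C)[C@H](O[Si](C)(C)C(C)(C)C)C=C | intermediate (not isolated)
9 | (R)-7-[(R)-1-(tert-butyldimethylsilyloxy)prop-2-en-1-yl]-7-methyloxepan-2-one | O=C1CCCC[C@](C)([C@H](O[Si](C)(C)C(C)(C)C)C=C)O1 | intermediate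
10 | lithium enolate of 9 (lithium 4,5,6,7-tetrahydrooxepin-2-olate with the C7 substituents of 9) | [Li+].[O-]C1=CCCC[C@](C)([C@H](O[Si](C)(C)C(C)(C)C)C=C)O1 | intermediate (not isolated)
11 | (7R)-7-[(R)-1-(tert-butyldimethylsilyloxy)prop-2-en-1-yl]-7-methyl-3-(phenylselanyl)oxepan-2-one (C3 epimers) | O=C1C([Se]c2ccccc2)CCC[C@](C)([C@H](O[Si](C)(C)C(C)(C)C)C=C)O1 | intermediate
12 | selenoxide of 11: (7R)-7-[(R)-1-(tert-butyldimethylsilyloxy)prop-2-en-1-yl]-7-methyl-3-(phenylseleninyl)oxepan-2-one | O=C1C([Se](=O)c2ccccc2)CCC[C@](C)([C@H](O[Si](C)(C)C(C)(C)C)C=C)O1 | intermediate (not isolated)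
13 | (R)-7-[(R)-1-(tert-butyldimethylsilyloxy)prop-2-en-1-yl]-7-methyl-6,7-dihydrooxepin-2(5H)-one | O=C1C=CCC[C@](C)([C@H](O[Si](C)(C)C(C)(C)C)C=C)O1 | intermediate
14 | (R)-7-[(R)-1-(tert-butyldimethylsilyloxy)prop-2-en-1-yl]-3-iodo-7-methyl-6,7-dihydrooxepin-2(5H)-one | O=C1C(I)=CCC[C@](C)([C@H](O[Si](C)(C)C(C)(C)C)C=C)O1 | intermediate
15 | prop-2-yn-1-ol (propargyl alcohol) | C#CCO | starting material
16 | 4-methyl-1-oxa-2-magnesacyclopent-3-ene (cyclic alkenylmagnesium alkoxide) | CC1=C[Mg]OC1 | intermediate (not isolated)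
17 | (Z)-3-iodo-2-methylprop-2-en-1-ol | I/C=C(/C)CO | intermediate
18 | (Z)-tert-butyl[(3-iodo-2-methylprop-2-en-1-yl)oxy]dimethylsilane | I/C=C(/C)CO[Si](C)(C)C(C)(C)C | intermediate
19 | (Z)-tert-butyldimethyl[(2-methylpenta-2,4-dien-1-yl)oxy]silane | C=C/C=C(/C)CO[Si](C)(C)C(C)(C)C | intermediate
20 | 9-[(Z)-5-(tert-butyldimethylsilyloxy)-4-methylpent-3-en-1-yl]-9-borabicyclo[3.3.1]nonane | B1(CC/C=C(/C)CO[Si](C)(C)C(C)(C)C)C2CCCC1CCC2 | intermediate (not isolated)
21 | (R)-3-[(Z)-5-(tert-butyldimethylsilyloxy)-4-methylpent-3-en-1-yl]-7-[(R)-1-(tert-butyldimethylsilyloxy)prop-2-en-1-yl]-7-methyl-6,7-dihydrooxepin-2(5H)-one | O=C1C(CC/C=C(/C)CO[Si](C)(C)C(C)(C)C)=CCC[C@](C)([C@H](O[Si](C)(C)C(C)(C)C)C=C)O1 | intermediate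
22 | but-2-yn-1-ol | CC#CCO | starting material
23 | sodium 2,2-bis(2-methoxyethoxy)-3-methyl-1-oxa-2-aluminacyclopent-3-en-2-uide (cyclic alkenylalanate) | CC1=CCO[Al-]1(OCCOC)OCCOC.[Na+] | intermediate (not isolated)
24 | (Z)-3-iodobut-2-en-1-ol | C/C(I)=C/CO | intermediate
25 | (Z)-tert-butyl[(3-iodobut-2-en-1-yl)oxy]dimethylsilane | C/C(I)=C/CO[Si](C)(C)C(C)(C)C | intermediate
26 | 9-BBN adduct of 21 at the vinyl terminus (boron on C10) | O=C1C(CC/C=C(/C)CO[Si](C)(C)C(C)(C)C)=CCC[C@](C)([C@H](O[Si](C)(C)C(C)(C)C)CCB2C3CCCC2CCC3)O1 | intermediate (not isolated)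
27 | (R)-7-[(R,Z)-1,6-bis(tert-butyldimethylsilyloxy)-4-methylhex-4-en-1-yl]-3-[(Z)-5-(tert-butyldimethylsilyloxy)-4-methylpent-3-en-1-yl]-7-methyl-6,7-dihydrooxepin-2(5H)-one | O=C1C(CC/C=C(/C)CO[Si](C)(C)C(C)(C)C)=CCC[C@](C)([C@H](O[Si](C)(C)C(C)(C)C)CC/C(C)=C\CO[Si](C)(C)C(C)(C)C)O1 | intermediate
28 | (R)-7-[(R,Z)-1,6-dihydroxy-4-methylhex-4-en-1-yl]-3-[(Z)-5-hydroxy-4-methylpent-3-en-1-yl]-7-methyl-6,7-dihydrooxepin-2(5H)-one (CNP0139192.1) | C/C(=C/CCC1=CCC[C@](C)([C@H](O)CC/C(C)=C\CO)OC1=O)CO | target

**Step count**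

Total: 16 steps. Longest linear sequence: 11 steps (steps 1–8, 12, 15, 16). Steps 9–11 and 13–14 are side branches.

**Steps most likely to fail**

1. Step 2. The lithium-centred chair is loose, so simple diastereoselection may be weak. The congested adduct may also revert (retro-aldol), or acrolein may polymerise, before the quench. Fallback: a boron-mediated aldol. Setting out from enolate 4, chlorodicyclohexylborane (THF, −78 °C) would exchange lithium for boron to give dicyclohexyl[(2-methylcyclohex-1-en-1-yl)oxy]borane F1. Its short B–O bonds tighten the six-membered transition state and the addition does not revert. Addition to acrolein 3 and oxidative work-up (MeOH, pH 7 buffer, H2O2, 0 °C) would come back to the route at anti aldol 5.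

2. Step 3. Epoxidation of this neopentyl-type carbinol may be too slow, the titanium alkoxide may induce retro-aldol cleavage, or the rate difference between the enantiomers may be too small, leaving material of low enantiomeric purity. Fallback: take the absolute configuration from the chiral pool instead of a resolution. Setting out from enol silane 2 (converted into enolate 4 as in step 2), addition to (R)-2,2-dimethyl-1,3-dioxolane-4-carbaldehyde F2 should follow the Felkin–Anh sense (attack anti to the α-oxygen) within the same chair. It would give (R)-2-[(S)-[(R)-2,2-dimethyl-1,3-dioxolan-4-yl](hydroxy)methyl]-2-methylcyclohexan-1-one F3. Silylation (TBSOTf, 2,6-lutidine) would give (R)-2-[(S)-(TBSO)[(R)-2,2-dimethyl-1,3-dioxolan-4-yl]methyl]-2-methylcyclohexan-1-one F4. Aqueous AcOH would free the diol (R)-2-[(1S,2R)-1-(TBSO)-2,3-dihydroxypropyl]-2-methylcyclohexan-1-one F5. Deoxygenation of the vicinal diol to the alkene (I2, PPh3, imidazole, toluene, 80 °C) would come back to the route at ketone 7.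

3. Step 8. The amine-promoted addition–elimination may stall on the seven-membered enoate, which is a poorer acceptor than an enone, so that iodination stays incomplete or reverses on work-up. Fallback: form the C3–C1′ bond by enolate alkylation before the ring alkene is introduced. Borane 20 would be oxidised (NaOH, H2O2) to (Z)-5-(TBSO)-4-methylpent-3-en-1-ol F6, and this converted (I2, PPh3, imidazole) into (Z)-tert-butyl[(5-iodo-2-methylpent-2-en-1-yl)oxy]dimethylsilane F7. Setting out from lactone 9, enolisation (LiN(iPr)2, THF/DMPU, −78 °C) and alkylation with F7 would give (7R)-3-[(Z)-5-(TBSO)-4-methylpent-3-en-1-yl]-7-[(R)-1-(TBSO)prop-2-en-1-yl]-7-methyloxepan-2-one F8. A second enolisation and PhSeBr would give (7R)-3-[(Z)-5-(TBSO)-4-methylpent-3-en-1-yl]-7-[(R)-1-(TBSO)prop-2-en-1-yl]-7-methyl-3-(phenylselanyl)oxepan-2-one F9. Oxidation (H2O2, pyridine) with syn-elimination toward C4 would come back to the route at enoate 21; any exocyclic alkene isomer would have to be separated.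

**Further compounds**

F1 | step 2 | dicyclohexyl[(2-methylcyclohex-1-en-1-yl)oxy]borane | CC1=C(OB(C2CCCCC2)C2CCCCC2)CCCC1
F2 | step 3 | (R)-2,2-dimethyl-1,3-dioxolane-4-carbaldehyde | O=C[C@H]1COC(C)(C)O1
F3 | step 3 | (R)-2-[(S)-[(R)-2,2-dimethyl-1,3-dioxolan-4-yl](hydroxy)methyl]-2-methylcyclohexan-1-one | O=C1CCCC[C@]1(C)[C@H](O)[C@H]1COC(C)(C)O1
F4 | step 3 | (R)-2-[(S)-(tert-butyldimethylsilyloxy)[(R)-2,2-dimethyl-1,3-dioxolan-4-yl]methyl]-2-methylcyclohexan-1-one | O=C1CCCC[C@]1(C)[C@H](O[Si](C)(C)C(C)(C)C)[C@H]1COC(C)(C)O1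
F5 | step 3 | (R)-2-[(1S,2R)-1-(tert-butyldimethylsilyloxy)-2,3-dihydroxypropyl]-2-methylcyclohexan-1-one | O=C1CCCC[C@]1(C)[C@H](O[Si](C)(C)C(C)(C)C)[C@H](O)CO
F6 | step 8 | (Z)-5-(tert-butyldimethylsilyloxy)-4-methylpent-3-en-1-ol | OCC/C=C(/C)CO[Si](C)(C)C(C)(C)C
F7 | step 8 | (Z)-tert-butyl[(5-iodo-2-methylpent-2-en-1-yl)oxy]dimethylsilane | ICC/C=C(/C)CO[Si](C)(C)C(C)(C)C
F8 | step 8 | (7R)-3-[(Z)-5-(tert-butyldimethylsilyloxy)-4-methylpent-3-en-1-yl]-7-[(R)-1-(tert-butyldimethylsilyloxy)prop-2-en-1-yl]-7-methyloxepan-2-one (C3 epimers) | O=C1C(CC/C=C(/C)CO[Si](C)(C)C(C)(C)C)CCC[C@](C)([C@H](O[Si](C)(C)C(C)(C)C)C=C)O1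
F9 | step 8 | (7R)-3-[(Z)-5-(tert-butyldimethylsilyloxy)-4-methylpent-3-en-1-yl]-7-[(R)-1-(tert-butyldimethylsilyloxy)prop-2-en-1-yl]-7-methyl-3-(phenylselanyl)oxepan-2-one (C3 epimers) | O=C1C(CC/C=C(/C)CO[Si](C)(C)C(C)(C)C)([Se]c2ccccc2)CCC[C@](C)([C@H](O[Si](C)(C)C(C)(C)C)C=C)O1
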